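The five-membered oxygen ring (O1, C2, C3, C3a, C7a) is disconnected across O1–C2 and C3a–C3, so that the benzene ring supplies its phenolic oxygen and the ortho carbon as a 1,3-C,O-dinucleophile and a four-carbon enal, 4-chloro-3-(chloromethyl)but-2-enal, acts as 1,2-dielectrophile. In one flask a silyl-masked ortho-oxyaryl Grignard reagent is transferred via titanium under chiral BINOLate catalysis to the aldehyde (C3 carbinol), then fluoride frees the phenoxide, which closes the ring by SN2′ attack at C2. The step exploits the C3 carbinol next to the allylic C2–O1 bond and the exocyclic methylene on the C2 side chain, which the SN2′ displacement creates. Acetylation, chloride-to-aldehyde oxidation and tigloylation complete the route.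

Key step: step 5

Remark: the target is read as the 2,3-trans (2S,3R) dihydrobenzofuran with an (R)-configured benzylic (E)-2-methylbut-2-enoate (tiglate); compounds 1, 5, 6 and 17 are taken as commercial.

Step 1
Reactants: 1 1-(4-hydroxy-3-iodophenyl)ethan-1-one
Product: 2 1-(4-{[tert-butyl(dimethyl)silyl]oxy}-3-iodophenyl)ethan-1-one
Conditions: TBSCl, imidazole, DMF, rt
Reagents that add atoms: tert-butyldimethylsilyl chloride, CC(C)(C)[Si](C)(C)Cl
Why: Imidazole-promoted O-silylation removes the acidic phenol before the borane reduction and installs the aryl silyl ether that serves as the fluoride-labile trigger in step 5.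

Step 2
Reactants: 2 aryl silyl ether ketone
Product: 3 (1R)-1-(4-{[tert-butyl(dimethyl)silyl]oxy}-3-iodophenyl)ethan-1-ol
Conditions: (S)-Me-CBS (10 mol%), BH3·SMe2, THF, −20 °C; MeOH
Reagents that add atoms: none
Why: Corey–Bakshi–Shibata reduction of an aryl methyl ketone, in which the (S)-oxazaborolidine treats the aryl group as the large substituent and should deliver the (R)-carbinol.

Step 3
Reactants: 3 (R)-benzylic alcohol
Product: 4 tert-butyl[(1R)-1-(4-{[tert-butyl(dimethyl)silyl]oxy}-3-iodophenyl)ethoxy]dimethylsilane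
Conditions: TBSCl, imidazole, DMF, rt
Reagents that add atoms: tert-butyldimethylsilyl chloride, CC(C)(C)[Si](C)(C)Cl
Why: Silylation of the secondary alcohol gives an alkyl silyl ether that should survive the later aryl-selective fluoride cleavage; the stereocentre is not touched.

Step 4
Reactants: 5 1,3-dichloropropan-2-one; 6 (triphenylphosphoranylidene)acetaldehyde
Product: 7 4-chloro-3-(chloromethyl)but-2-enal
Conditions: toluene, 80 °C (5 in excess)
Reagents that add atoms: none
Why: Wittig olefination of the strongly electrophilic α,α′-dichloro ketone by the formyl-stabilised ylide; the ketone is symmetric, so no alkene geometry has to be controlled.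

Step 5
Reactants: 4 bis-silylated (R)-aryl iodide; 7 4-chloro-3-(chloromethyl)but-2-enal
Product: 12 (2S,3R)-5-[(1R)-1-{[tert-butyl(dimethyl)silyl]oxy}ethyl]-2-(3-chloroprop-1-en-2-yl)-2,3-dihydro-1-benzofuran-3-ol, via arylmagnesium chloride 8 (not isolated), via aryltitanium triisopropoxide 9 (not isolated), via allylic alcohol 10 (not isolated), via caesium phenoxide 11 (not isolated)
Conditions: i-PrMgCl, THF, −20 to 0 °C; Ti(OiPr)4, CH2Cl2, −78 °C; (R)-3-(3,5-diphenylphenyl)-H8-BINOL (5 mol%), 7, 0 °C; then MeOH, CsF (excess), DMF, rt, same flask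
Reagents that add atoms: none
Why: Iodine–magnesium exchange gives 8, transmetalation gives 9, and the chiral titanium H8-BINOLate should transfer the aryl group to the aldehyde carbon of 7 in a 1,2-addition (aryl–C3 bond, alcohol 10); methanol then frees the carbinol and CsF cleaves only the aryl silyl ether, so that phenoxide 11 attacks C2 in an intramolecular SN2′ displacement of chloride (O1–C2 bond) that also creates the exocyclic methylene. The closest known reaction types are the titanium-BINOLate-catalysed asymmetric arylation of aldehydes by ArMgX/Ti(OiPr)4 and the base-mediated SN2′ cyclisation of ortho-(4-halobut-2-enyl)phenols to 2-isopropenyl-2,3-dihydrobenzofurans. The five-membered oxygen ring closes in the 5-exo-trig mode, whereas direct SN2 attack at CH2Cl would require a seven-membered ring. C3 is set by the catalyst (Re-face aryl delivery is expected for the R ligand by analogy with BINOL-titanium alkylations, giving the 1S carbinol that becomes 3R in the ring), and C2 is set by C3 through allylic 1,3-strain: C3–H eclipses the trisubstituted alkene, the aryl group and the OH lie on opposite faces, and O1 must add from the aryl face, which places the new alkenyl group trans to the C3 oxygen. The step needs 1,2- over 1,4-addition (secured by the aryltitanium reagent and the β,β-disubstituted enal), aryl over alkyl silyl ether cleavage (CsF) and O-alkylation by the phenoxide only (the C3 hydroxyl stays protonated in the presence of MeOH).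

Step 6
Reactants: 12 trans-3-hydroxy dihydrobenzofuran
Product: 13 (2S,3R)-5-[(1R)-1-{[tert-butyl(dimethyl)silyl]oxy}ethyl]-2-(3-chloroprop-1-en-2-yl)-2,3-dihydro-1-benzofuran-3-yl acetate
Conditions: Ac2O, pyridine, DMAP (cat.), CH2Cl2, 0 °C
Reagents that add atoms: acetic anhydride, CC(=O)OC(C)=O
Why: DMAP-catalysed acylation of the only free hydroxyl group, with retention at C3.

Step 7
Reactants: 13 allylic chloride acetate
Product: 15 (2S,3R)-5-[(1R)-1-{[tert-butyl(dimethyl)silyl]oxy}ethyl]-2-(3-oxoprop-1-en-2-yl)-2,3-dihydro-1-benzofuran-3-yl acetate, via N-alkoxymorpholinium chloride 14 (not isolated)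
Conditions: NMO (excess), NaHCO3, MeCN, 50 °C
Reagents that add atoms: N-methylmorpholine N-oxide, C[N+]1([O-])CCOCC1
Why: Ganem-type N-oxide oxidation (a Kornblum-type process), in which O-alkylation of NMO by the allylic chloride and base-induced loss of N-methylmorpholine from 14 should give the 2-substituted acrolein; SN2 and SN2′ attack are degenerate at this 2-substituted allyl unit and no stereocentre is involved.

Step 8
Reactants: 15 silyl-protected enal acetate
Product: 16 (2S,3R)-5-[(1R)-1-hydroxyethyl]-2-(3-oxoprop-1-en-2-yl)-2,3-dihydro-1-benzofuran-3-yl acetate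
Conditions: HF·pyridine, pyridine, THF, 0 °C to rt
Reagents that add atoms: none
Why: Buffered fluoride cleavage of the secondary silyl ether, which should leave the acetate, the enal and all stereocentres untouched.

Step 9
Reactants: 16 benzylic alcohol; 17 (2E)-2-methylbut-2-enoyl chloride (tigloyl chloride)
Product: 18 (1R)-1-[(2S,3R)-3-acetoxy-2-(3-oxoprop-1-en-2-yl)-2,3-dihydro-1-benzofuran-5-yl]ethyl (2E)-2-methylbut-2-enoate
Conditions: pyridine, DMAP (cat.), CH2Cl2, 0 °C
Reagents that add atoms: none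
Why: Acylation of the secondary alcohol by the acid chloride proceeds with retention at the carbinol carbon; pyridine in place of a trialkylamine should avoid the vinylketene pathway that would deconjugate the E-configured tigloyl unit.

Compound list
1 | 1-(4-hydroxy-3-iodophenyl)ethan-1-one | CC(=O)c1ccc(O)c(I)c1 | starting material
2 | 1-(4-{[tert-butyl(dimethyl)silyl]oxy}-3-iodophenyl)ethan-1-one | CC(=O)c1ccc(O[Si](C)(C)C(C)(C)C)c(I)c1 | intermediate
3 | (1R)-1-(4-{[tert-butyl(dimethyl)silyl]oxy}-3-iodophenyl)ethan-1-ol | C[C@@H](O)c1ccc(O[Si](C)(C)C(C)(C)C)c(I)c1 | intermediate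
4 | tert-butyl[(1R)-1-(4-{[tert-butyl(dimethyl)silyl]oxy}-3-iodophenyl)ethoxy]dimethylsilane | C[C@@H](O[Si](C)(C)C(C)(C)C)c1ccc(O[Si](C)(C)C(C)(C)C)c(I)c1 | intermediate
5 | 1,3-dichloropropan-2-one | O=C(CCl)CCl | starting material
6 | (triphenylphosphoranylidene)acetaldehyde | O=CC=P(c1ccccc1)(c1ccccc1)c1ccccc1 | starting material
7 | 4-chloro-3-(chloromethyl)but-2-enal | O=CC=C(CCl)CCl | intermediate
8 | [2-{[tert-butyl(dimethyl)silyl]oxy}-5-[(1R)-1-{[tert-butyl(dimethyl)silyl]oxy}ethyl]phenyl]magnesium chloride | C[C@@H](O[Si](C)(C)C(C)(C)C)c1ccc(O[Si](C)(C)C(C)(C)C)c([Mg]Cl)c1 | intermediate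
9 | [2-{[tert-butyl(dimethyl)silyl]oxy}-5-[(1R)-1-{[tert-butyl(dimethyl)silyl]oxy}ethyl]phenyl]titanium triisopropoxide | C[C@@H](O[Si](C)(C)C(C)(C)C)c1ccc(O[Si](C)(C)C(C)(C)C)c([Ti](OC(C)C)(OC(C)C)OC(C)C)c1 | intermediate
10 | (1S)-1-[2-{[tert-butyl(dimethyl)silyl]oxy}-5-[(1R)-1-{[tert-butyl(dimethyl)silyl]oxy}ethyl]phenyl]-4-chloro-3-(chloromethyl)but-2-en-1-ol | O[C@@H](C=C(CCl)CCl)c1cc(ccc1O[Si](C)(C)C(C)(C)C)[C@@H](C)O[Si](C)(C)C(C)(C)C | intermediate
11 | caesium 4-[(1R)-1-{[tert-butyl(dimethyl)silyl]oxy}ethyl]-2-[(1S)-4-chloro-3-(chloromethyl)-1-hydroxybut-2-en-1-yl]phenolate | O[C@@H](C=C(CCl)CCl)c1cc(ccc1[O-])[C@@H](C)O[Si](C)(C)C(C)(C)C.[Cs+] | intermediate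
12 | (2S,3R)-5-[(1R)-1-{[tert-butyl(dimethyl)silyl]oxy}ethyl]-2-(3-chloroprop-1-en-2-yl)-2,3-dihydro-1-benzofuran-3-ol | C=C(CCl)[C@@H]1Oc2ccc([C@@H](C)O[Si](C)(C)C(C)(C)C)cc2[C@H]1O | intermediate
13 | (2S,3R)-5-[(1R)-1-{[tert-butyl(dimethyl)silyl]oxy}ethyl]-2-(3-chloroprop-1-en-2-yl)-2,3-dihydro-1-benzofuran-3-yl acetate | C=C(CCl)[C@@H]1Oc2ccc([C@@H](C)O[Si](C)(C)C(C)(C)C)cc2[C@H]1OC(C)=O | intermediate
14 | 4-({2-[(2S,3R)-3-acetoxy-5-[(1R)-1-{[tert-butyl(dimethyl)silyl]oxy}ethyl]-2,3-dihydro-1-benzofuran-2-yl]prop-2-en-1-yl}oxy)-4-methylmorpholin-4-ium chloride | C=C(CO[N+]1(C)CCOCC1)[C@@H]1Oc2ccc([C@@H](C)O[Si](C)(C)C(C)(C)C)cc2[C@H]1OC(C)=O.[Cl-] | intermediate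
15 | (2S,3R)-5-[(1R)-1-{[tert-butyl(dimethyl)silyl]oxy}ethyl]-2-(3-oxoprop-1-en-2-yl)-2,3-dihydro-1-benzofuran-3-yl acetate | C=C(C=O)[C@@H]1Oc2ccc([C@@H](C)O[Si](C)(C)C(C)(C)C)cc2[C@H]1OC(C)=O | intermediate
16 | (2S,3R)-5-[(1R)-1-hydroxyethyl]-2-(3-oxoprop-1-en-2-yl)-2,3-dihydro-1-benzofuran-3-yl acetate | C=C(C=O)[C@@H]1Oc2ccc([C@@H](C)O)cc2[C@H]1OC(C)=O | intermediate
17 | (2E)-2-methylbut-2-enoyl chloride (tigloyl chloride) | C/C=C(\C)C(Cl)=O | starting material
18 | (1R)-1-[(2S,3R)-3-acetoxy-2-(3-oxoprop-1-en-2-yl)-2,3-dihydro-1-benzofuran-5-yl]ethyl (2E)-2-methylbut-2-enoate | C=C(C=O)[C@@H]1Oc2ccc([C@@H](C)OC(=O)/C(C)=C/C)cc2[C@H]1OC(C)=O | target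

Total step count: 9. Longest linear sequence: 8 steps (1, 2, 3, 5, 6, 7, 8, 9).

Steps most likely to fail

Step 5. The enantiofacial control of the aryl transfer may erode, because the ortho-silyloxy group and residual magnesium salts can open an uncatalysed pathway; the C2/C3-epimeric trans isomer would then be carried forward as a diastereomer. The fallback sets out from 4 (through 8) and returns at 12. Intermediate 8 is quenched with B(OMe)3 and hydrolysed to [2-{[tert-butyl(dimethyl)silyl]oxy}-5-[(1R)-1-{[tert-butyl(dimethyl)silyl]oxy}ethyl]phenyl]boronic acid F1. Boron-to-zinc exchange with Et2Zn (toluene, 60 °C) and amino-alcohol-catalysed aryl transfer to 7 should give 10, which is isolated and purified. The catalyst is the antipode of 3-exo-morpholinoisoborneol that delivers aryl to the Re face, expected to be the (+)-form. A separate CsF/DMF treatment then effects the SN2′ closure to 12.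

Step 7. O-Alkylation of the N-oxide by the allylic chloride may be sluggish, and on prolonged heating base-induced loss of acetic acid across C2–C3 would aromatise the ring to the benzofuran. The fallback sets out from 13 and returns at 15. Displacement of chloride with HCO2Na (Bu4NI cat., DMF, 40 °C) should give 2-[(2S,3R)-3-acetoxy-5-[(1R)-1-{[tert-butyl(dimethyl)silyl]oxy}ethyl]-2,3-dihydro-1-benzofuran-2-yl]prop-2-en-1-yl formate F2. Selective methanolysis of the formate (KHCO3, MeOH, 0 °C) should give (2S,3R)-5-[(1R)-1-{[tert-butyl(dimethyl)silyl]oxy}ethyl]-2-(3-hydroxyprop-1-en-2-yl)-2,3-dihydro-1-benzofuran-3-yl acetate F3, and MnO2 (CH2Cl2, rt) oxidises this allylic alcohol to 15.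

Step 4. The ylide may olefinate product 7 a second time (vinylogous chain extension) or be C-alkylated by the α-chloro ketone. The fallback sets out from 5 and returns at 7. Olefination with Ph3P=CHCO2Et (CH2Cl2, rt) gives ethyl 4-chloro-3-(chloromethyl)but-2-enoate F4, reduction with i-Bu2AlH (CH2Cl2, −78 °C) gives 4-chloro-3-(chloromethyl)but-2-en-1-ol F5, and MnO2 oxidation gives 7.

Further compounds
F1 | step 5 | [2-{[tert-butyl(dimethyl)silyl]oxy}-5-[(1R)-1-{[tert-butyl(dimethyl)silyl]oxy}ethyl]phenyl]boronic acid | C[C@@H](O[Si](C)(C)C(C)(C)C)c1ccc(O[Si](C)(C)C(C)(C)C)c(B(O)O)c1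
F2 | step 7 | 2-[(2S,3R)-3-acetoxy-5-[(1R)-1-{[tert-butyl(dimethyl)silyl]oxy}ethyl]-2,3-dihydro-1-benzofuran-2-yl]prop-2-en-1-yl formate | C=C(COC=O)[C@@H]1Oc2ccc([C@@H](C)O[Si](C)(C)C(C)(C)C)cc2[C@H]1OC(C)=O
F3 | step 7 | (2S,3R)-5-[(1R)-1-{[tert-butyl(dimethyl)silyl]oxy}ethyl]-2-(3-hydroxyprop-1-en-2-yl)-2,3-dihydro-1-benzofuran-3-yl acetate | C=C(CO)[C@@H]1Oc2ccc([C@@H](C)O[Si](C)(C)C(C)(C)C)cc2[C@H]1OC(C)=O
F4 | step 4 | ethyl 4-chloro-3-(chloromethyl)but-2-enoate | CCOC(=O)C=C(CCl)CCl
F5 | step 4 | 4-chloro-3-(chloromethyl)but-2-en-1-ol | OCC=C(CCl)CCl
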